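Assumption (numbering): cage atoms carry longipinane numbers in every intermediate: C1–C2–C3 is the three-carbon bridge, C4 and C11 are the ring-fusion carbons, C5 and C10 are the one-carbon bridges of the four-membered ring, C6–C9 complete the seven-membered ring, and C12 is the carbon on C3. Open-chain compounds 3–12 carry their own chain numbers. The target is taken as (4R,5S,7R,9R,10R,11R) from its SMILES.

## Analysis of the target

Target 31 is a longipin-2-en-1-one. A cyclobutane (C4–C5–C11–C10) is bridged on one face by the enone unit C1(=O)–C2=C3(CH3) and on the other by the chain C6–C7–C8–C9, which closes the seven-membered ring between C5 and C10. The four cage stereocentres (C4, C5, C10, C11) are locked to each other by the ring fusion, so for the cage only the absolute sense has to be controlled. It is decided at C10, whose methyl group points to the enone bridge and whose C9 substituent points to C5. C7 and C9 are both R and anti (trans on the seven-membered ring); they carry two different esters on two very similar neopentyl carbinols, which makes their differentiation the second problem. Sensitive groups are the enone, the senecioate (prone to deconjugation by amine bases), the two esters (1,3-acyl migration) and the strained ring. An oxygen on C5 together with a carbonyl at C1 would be a β-hydroxy ketone whose Cα–Cβ bond is a cyclobutane bond, and such a system opens by retro-aldol cleavage. The synthesis is hard because C5 lies between the two ring-fusion carbons and the quaternary C6, and because the bicyclo[3.1.1]heptane has to be made as one enantiomer. The strategy rests on the C5–C6 bond: it joins a cyclobutane carbon to the gem-dimethyl carbon, and C6 is α to the oxidised C7. C5 can therefore be a cyclobutanone carbonyl, attacked by a C6 enolate of a C7/C9 β-diketone arm that hangs from C10.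

## Retrosynthetic reasoning

**C9–O ester.** 31 is cut to hydroxy ester 29 and acid chloride 30. The senecioate comes off first because it is the group most easily isomerised and should be carried through as few steps as possible.

**C9–H together with the C7 ester.** 29 is traced to hydroxy ketone 27 and aldehyde 28 by an Evans–Tishchenko reduction. The aldehyde becomes the C7 ester and gives its hydride to C9 from the side of O7. One operation thus places the isovalerate on the right oxygen and sets C9 anti to C7, and no acylating agent has to tell the two neopentyl carbinols apart.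

**C7–H.** 27 comes from trione 26 by reduction of one of two similar, hindered carbonyls with control of the face. A ketoreductase offers reagent control here, where a hydride reagent would be hard to predict.

**C1 oxidation level and the C2=C3 position.** 26 is traced to alcohol 24, which has a C1 carbinol and the exocyclic C3=C12 alkene; oxidation and base-mediated conjugation give the enone. C1 is held as a carbinol until C5 has lost its oxygen. A C5 alkoxide β to a C1 ketone would cleave C5–C11 (or, vinylogously, C4–C5) by strain-driven retro-aldol reaction, so the enone must not be present during the aldol step or the deoxygenation.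

**C5–O.** 24 comes from cyclic thionocarbonate 22, made from diol 21, itself from silyl ether 20. The tertiary C5 hydroxyl is flanked by C6 and by the syn C1 oxygen and is hard to derivatise from outside; the 1,3-syn C1 hydroxyl delivers the thiocarbonyl group intramolecularly. Radical scission then removes the oxygen at C5 and returns the C1 alcohol that the next step needs.

**C5–C6 (key disconnection).** 20 is opened to bicyclic diketone 18 through dianion 19. Cutting here removes the seven-membered ring and the contact between two fully substituted carbons, and leaves a bicyclo[3.1.1]heptan-6-one that a single cycloaddition can make. The forward reaction must form a tertiary carbanion at C6 and add it to the hindered but strained C5 carbonyl.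

**C8–C9 of the arm.** 18 comes from aldol 17, and 17 from aldehyde 15 and ketone 16. A boron enolate is used because it adds to the aldehyde and leaves the cyclobutanone alone.

**The four-membered ring: C5–C11 and C4–C10.** 15 comes from alcohol 14 and silyl ether 13. Cyclobutanone 13 is opened to vinylketene 12, generated from acid 10 through acid chloride 11. Chain atoms map onto the cage as C1→C5, C2→C4, C3→C3, C4→C2, C5→C1, C6→C11, C7→C10, C8→C9. This disconnection gives the bridged ketone with the carbonyl on a one-carbon bridge in one step. The E geometry of the chain C6=C7 alkene sets the C10 configuration, and the chain C5 silyloxy stereocentre (cage C1) chooses the alkene face and so the absolute sense of the cage. That stereocentre is later erased when C1 becomes the ketone.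

**Chain C4–C5.** Acid 10 comes from ester 9 and alcohol 8, and 8 from enal 5 and silyl dienolate 7 by a catalytic enantioselective vinylogous aldol reaction. This is the only step that needs an external source of chirality for the cage.

**Small fragments.** 5 comes from alcohol 4 and ester 3, and 3 from ketone 1 and phosphonate 2 by an E-selective olefination. 7 comes from ester 6.

## Alternatives that were turned down

**Alternative 1: tethered cyclopentadiene Diels–Alder, then semipinacol shift.**
- Disconnection: C4–C5 and C1–C11 of a norbornene, followed by a 1,2-shift of C10 from C1 to C11.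
- Forward key step: triene A2, a 5,5-disubstituted 1-silyloxycyclopentadiene with an E-vinylboronate on a four-carbon tether from C10, cyclises to norbornene A1. Oxidation of the C–B bond, activation of the endo oxygen and migration of the C1–C10 bond would then give the bicyclo[3.1.1]heptenone.
- For: two rings and C4, C5 and C11 form in one stereospecific step. C5 arrives as C–H, so no deoxygenation is needed. C7 and C9 are already carbinols with different protecting groups, so no enzyme and no late differentiation of two ketones is needed. On this last point it is stronger than the chosen route.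
- Against: both diene termini are adjacent to C10, so the tether does not decide whether C5 bonds to C4 or to C1. The dienophile carbon C5 is neopentyl and only weakly activated by boron, and the tether ring is seven-membered. A2 already contains the C10 quaternary centre and both carbinols as single isomers, which means a long sequence before the key step. The shift converts a norbornane into the more strained bicyclo[3.1.1]heptane, against the usual direction of such rearrangements, with migration of C2 or fragmentation as competitors.
- Comparison: the chosen route puts its risk into one bond formation on a substrate made by a dependable cycloaddition, and sets C10 from an alkene geometry rather than by an asymmetric quaternary-centre synthesis.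

**Alternative 2: terpene cyclase.**
- Disconnection: C5–C11, C5–C6 and C4–C10 in one cationic cascade.
- Forward key step: an ionisation-initiated sesquiterpene synthase folds farnesyl diphosphate A4 to α-longipinene A3.
- For: nothing matches its step count to the complete skeleton with all four cage stereocentres and no protecting groups. In skeleton economy it is clearly stronger than the chosen route.
- Against: A3 has no oxygen. C1 can be oxidised like any allylic methylene, but C7 and C9 are unactivated methylenes next to quaternary carbons, with the more accessible C8 between them and no directing group. Two site- and face-selective hydroxylations in the anti sense, followed by two different acylations, have no defensible chemical solution and would need further engineered oxygenases. The enzyme must also give the right enantiomeric series cleanly.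
- Comparison: the chosen route brings the C7 and C9 oxygens in from the start, as the diketone that is also the nucleophile of the key step.

**Alternative 3: cyclopropenone insertion into a bridged bicyclobutane.**
- Disconnection: C11–C1 and C4–C3; the enone bridge is inserted into the central bond of a bicyclobutane.
- Forward key step: a chiral rhodium catalyst inserts cyclopropenone A7 into the C4–C11 bond of meso bicyclobutane A6 to give enone A5.
- For: convergent. The cage configuration comes from a catalyst acting on an achiral substrate. C5 is C–H from the start, and strain release drives the step. On enantiocontrol by catalyst alone it is as strong as the chosen route.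
- Against: A6 (a bicyclobutane bridged by a four-carbon chain that carries the C6 gem-dimethyl group, the C10 methyl group and two ketals) has no short synthesis. Discrimination of the enantiotopic carbons C4 and C11 in a three-carbon insertion has no close analogy. A7 is fragile, and a methyl-bearing analogue would add a regiochemical problem, so the C3 methyl has to be added afterwards by conjugate addition and re-oxidation. The two identical ketals leave the same C7/C9 differentiation for the end.
- Comparison: the chosen key step is an enolate–carbonyl addition whose selectivity elements (dianion regiochemistry, tether geometry) can be read from the substrate.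

Key step: step 13

## Route

**Step 1**
Reactants: 1 1-(tert-butyldimethylsilyloxy)propan-2-one; 2 triethyl phosphonoacetate
Product: 3 ethyl (2E)-4-(tert-butyldimethylsilyloxy)-3-methylbut-2-enoate
Conditions: NaH, THF, 0 °C to rt; minor Z isomer removed by chromatography
Reagents that add atoms: none
Why: Horner–Wadsworth–Emmons olefination of an α-silyloxy ketone; the ester ends trans to the larger CH2OSi group, which is the geometry later needed at the C10–C11 alkene.

**Step 2**
Reactants: 3 ethyl (2E)-4-(tert-butyldimethylsilyloxy)-3-methylbut-2-enoate
Product: 4 (2E)-4-(tert-butyldimethylsilyloxy)-3-methylbut-2-en-1-ol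
Conditions: i-Bu2AlH, CH2Cl2, −78 °C; Rochelle salt
Reagents that add atoms: none
Why: 1,2-reduction of an enoate to the allylic alcohol; alkene geometry and silyl ether are unaffected.

**Step 3**
Reactants: 4 (2E)-4-(tert-butyldimethylsilyloxy)-3-methylbut-2-en-1-ol
Product: 5 (2E)-4-(tert-butyldimethylsilyloxy)-3-methylbut-2-enal
Conditions: MnO2, CH2Cl2, rt
Reagents that add atoms: none
Why: selective oxidation of an allylic alcohol to the enal under neutral conditions, without E/Z isomerisation.

**Step 4**
Reactants: 6 ethyl 3-methylbut-2-enoate
Product: 7 1-ethoxy-1-(tert-butyldimethylsilyloxy)-3-methylbuta-1,3-diene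
Conditions: LiN(i-Pr)2, THF, −78 °C; tert-butyldimethylsilyl chloride, DMPU
Reagents that add atoms: tert-butyldimethylsilyl chloride, CC(C)(C)[Si](C)(C)Cl
Why: γ-deprotonation of the senecioate gives the extended enolate, which is silylated on oxygen to the silyl dienol ether (ketene acetal geometry is irrelevant).

**Step 5**
Reactants: 5 (2E)-4-(tert-butyldimethylsilyloxy)-3-methylbut-2-enal; 7 1-ethoxy-1-(tert-butyldimethylsilyloxy)-3-methylbuta-1,3-diene
Product: 8 ethyl (2E,5S,6E)-8-(tert-butyldimethylsilyloxy)-5-hydroxy-3,7-dimethylocta-2,6-dienoate
Conditions: SiCl4, binaphthyldiamine-derived bisphosphoramide (5 mol %, the antipode that gives 5S), i-Pr2NEt (cat.), CH2Cl2, −78 °C; aq. NaHCO3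
Reagents that add atoms: none
Why: Lewis-base-catalysed vinylogous Mukaiyama aldol reaction; the dienolate reacts at its γ-carbon and the chiral phosphoramide-bound silicon cation selects the aldehyde face, which sets chain C5 (cage C1) as S. A 2Z by-product would be harmless, because the C2=C3 geometry is lost in step 8.

**Step 6**
Reactants: 8 ethyl (2E,5S,6E)-8-(tert-butyldimethylsilyloxy)-5-hydroxy-3,7-dimethylocta-2,6-dienoate
Product: 9 ethyl (2E,5S,6E)-8-(tert-butyldimethylsilyloxy)-5-(tert-butyldiphenylsilyloxy)-3,7-dimethylocta-2,6-dienoate
Conditions: tert-butyldiphenylsilyl chloride, imidazole, DMF, rt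
Reagents that add atoms: tert-butyldiphenylsilyl chloride, CC(C)(C)[Si](Cl)(c1ccccc1)c1ccccc1
Why: silylation of the secondary allylic alcohol; the diphenylsilyl ether is chosen because it survives the later acidic removal of the primary dimethylsilyl ether and is still cleaved by fluoride.

**Step 7**
Reactants: 9 ethyl (2E,5S,6E)-8-(tert-butyldimethylsilyloxy)-5-(tert-butyldiphenylsilyloxy)-3,7-dimethylocta-2,6-dienoate
Product: 10 (2E,5S,6E)-8-(tert-butyldimethylsilyloxy)-5-(tert-butyldiphenylsilyloxy)-3,7-dimethylocta-2,6-dienoic acid
Conditions: LiOH, THF/MeOH/H2O, 40 °C; 1 M HCl to pH 4, 0 °C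
Reagents that add atoms: lithium hydroxide (hydroxide oxygen), [Li+].[OH-]
Why: saponification of the conjugated ester; both silyl ethers are stable to aqueous hydroxide and to a brief, cold, mildly acidic work-up.

**Step 8**
Reactants: 10 (2E,5S,6E)-8-(tert-butyldimethylsilyloxy)-5-(tert-butyldiphenylsilyloxy)-3,7-dimethylocta-2,6-dienoic acid
Product: 13 7-[(tert-butyldimethylsilyloxy)methyl]-2-(tert-butyldiphenylsilyloxy)-7-methyl-4-methylidenebicyclo[3.1.1]heptan-6-one (cage C1 S with silyloxy syn to the carbonyl bridge; C10 methyl syn to the three-carbon bridge), via acid chloride 11 (not isolated), via vinylketene 12 (not isolated)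
Conditions: NaH, toluene, 0 °C; (COCl)2, rt; then slow addition to Et3N, toluene, 110 °C, high dilution
Reagents that add atoms: none
Why: intramolecular [2+2] cycloaddition of a vinylketene with a trisubstituted alkene, the established entry to bicyclo[3.1.1]heptan-6-ones; the ketene carbonyl carbon bonds to the less substituted alkene carbon, which gives the bridged and not the fused skeleton. Addition is suprafacial on the alkene, so the E geometry places the C10 methyl syn to the three-carbon bridge. Allylic 1,3-strain keeps the carbinol hydrogen in the alkene plane next to that methyl, so the tether reaches one face only and C4, C10 and C11 are set in the absolute sense of 31.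

**Step 9**
Reactants: 13 the bis-silylated bicyclic cyclobutanone
Product: 14 2-(tert-butyldiphenylsilyloxy)-7-(hydroxymethyl)-7-methyl-4-methylidenebicyclo[3.1.1]heptan-6-one (stereochemistry as in 13)
Conditions: HF·pyridine, pyridine, THF, 0 °C
Reagents that add atoms: none
Why: buffered fluoride cleaves the primary tert-butyldimethylsilyl ether much faster than the secondary tert-butyldiphenylsilyl ether; the buffer protects the exocyclic alkene.

**Step 10**
Reactants: 14 the C9 primary alcohol
Product: 15 2-(tert-butyldiphenylsilyloxy)-7-methyl-4-methylidene-6-oxobicyclo[3.1.1]heptane-7-carbaldehyde (stereochemistry as in 13)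
Conditions: Dess–Martin periodinane, pyridine, CH2Cl2, rt
Reagents that add atoms: none
Why: Dess–Martin oxidation of a neopentyl primary alcohol; the aldehyde has no α-hydrogen and cannot epimerise.

**Step 11**
Reactants: 15 the C9 aldehyde; 16 3-methylbutan-2-one
Product: 17 2-(tert-butyldiphenylsilyloxy)-7-(1-hydroxy-4-methyl-3-oxopentyl)-7-methyl-4-methylidenebicyclo[3.1.1]heptan-6-one (both C9 epimers; cage as in 13)
Conditions: n-Bu2BOTf, i-Pr2NEt, CH2Cl2, −78 °C (with 16); then 15, −78 to −20 °C; pH 7 buffer/MeOH, no peroxide
Reagents that add atoms: none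
Why: boron aldol reaction; the dibutylboron enolate forms on the methyl side of 16 and adds to aldehydes but not to ketones, so the cyclobutanone is untouched. Peroxide is left out of the work-up to avoid Baeyer–Villiger oxidation of the cyclobutanone, and the new C9 centre is removed in step 12.

**Step 12**
Reactants: 17 the β-hydroxy ketone
Product: 18 1-[2-(tert-butyldiphenylsilyloxy)-7-methyl-4-methylidene-6-oxobicyclo[3.1.1]heptan-7-yl]-4-methylpentane-1,3-dione (cage as in 13; cage labels: C5 cyclobutanone with the C9/C7 diketone arm on C10 anti to the three-carbon bridge)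
Conditions: Dess–Martin periodinane, pyridine, CH2Cl2, 0 °C to rt
Reagents that add atoms: none
Why: Dess–Martin oxidation of a β-hydroxy ketone to the 1,3-diketone; both C9 epimers converge.

**Step 13**
Reactants: 18 the bicyclic cyclobutanone with the β-diketone arm
Product: 20 (1S)-1-(tert-butyldiphenylsilyloxy)-5-hydroxylongipin-3(12)-ene-7,9-dione (cage as in 31; C5 hydroxyl syn to the C1 silyloxy group), via dilithium dianion 19 (not isolated)
Conditions: LiN(SiMe3)2 (1.05 equiv), THF, −78 °C; lithium 2,2,6,6-tetramethylpiperidide (1.3 equiv), −78 to −40 °C; AcOH, −78 °C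
Reagents that add atoms: none
Why: LiN(SiMe3)2 removes the acidic C8 proton; the piperidide, which has no β-hydrogen to transfer as hydride to the non-enolisable cyclobutanone, then removes the isopropyl methine proton at C6, the only γ-site because C10 is quaternary, and gives dianion 19. The more basic terminus C6 adds to the cyclobutanone carbonyl C5; the closest known reaction type is the γ-selective aldol addition of 1,3-diketone dianions to ketones. The seven-membered ring closes in a 7-(enolendo)-exo-trig mode, with the C8–C9 enolate twisting out of conjugation so that the C6 lobe can point at C5. C5 is the only new stereocentre and is fixed by the tether: the arm hangs from C10 on the cyclobutane face opposite the C1–C3 bridge, so C6 reaches only that face of the carbonyl and the oxygen is pushed to the side of the C1 silyloxy group. Conversion of the strained trigonal ring carbon into a tetrahedral one drives the addition, and the remaining C7–C9 diketonate makes C7 a poor acceptor, which disfavours reversal until the cold acetic acid quench. Attack through C8 would create a bicyclo[2.1.1]hexane and is reversible, so γ over α selectivity rests on the dianion regiochemistry. No second acceptor competes because C1 is carried as its silyl ether, which also closes the retro-aldol exit that a C5 alkoxide β to a C1 carbonyl would have.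

**Step 14**
Reactants: 20 the C1 silyl ether of the aldol product
Product: 21 (1S)-1,5-dihydroxylongipin-3(12)-ene-7,9-dione
Conditions: n-Bu4NF, AcOH, THF, rt to 40 °C
Reagents that add atoms: none
Why: fluoride cleavage of the silyl ether; acetic acid buffering keeps the C5 alkoxide concentration low, and the diketone, as the most acidic site, keeps C7 from acting as a retro-aldol acceptor.

**Step 15**
Reactants: 21 the 1,5-syn diol
Product: 22 1,5-O-thiocarbonyl derivative of 21 (six-membered cyclic thionocarbonate bridging O1 and O5)
Conditions: 1,1′-thiocarbonyldiimidazole, DMAP (cat.), toluene, 90 °C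
Reagents that add atoms: 1,1′-thiocarbonyldiimidazole, S=C(n1ccnc1)n1ccnc1
Why: the secondary C1 hydroxyl is thioacylated first and the hindered tertiary C5 hydroxyl then closes the six-membered ring intramolecularly, which the 1,3-syn arrangement of the two oxygens makes easy.

**Step 16**
Reactants: 22 the cyclic thionocarbonate
Product: 24 (1S)-1-hydroxylongipin-3(12)-ene-7,9-dione (C5–H; cage as in 31), via stannyl thiocarbonate 23 (not isolated)
Conditions: n-Bu3SnH (0.3 M), AIBN, toluene, 110 °C; then aq. KF, THF, rt
Reagents that add atoms: none
Why: Barton–McCombie deoxygenation of a cyclic thionocarbonate; the stannyl radical adds to sulfur and the ring opens at the C–O bond that gives the tertiary, strain-relieved C5 radical rather than the secondary C1 radical. Hydrogen can only be delivered to the open face of C5 because C6 is held on the other face by the seven-membered ring, which gives the C5 configuration of 31; fluoride work-up cleaves 23 to the C1 alcohol.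

**Step 17**
Reactants: 24 the C1 alcohol
Product: 26 (4R,5S,10R,11R)-longipin-2-ene-1,7,9-trione, via unconjugated enone 25 (not isolated)
Conditions: (n-Pr4N)RuO4 (cat.), N-methylmorpholine N-oxide, 4 Å MS, CH2Cl2, rt; then DBU, rt
Reagents that add atoms: none
Why: Ley–Griffith oxidation of the secondary alcohol spares the diketone; base then moves the exocyclic C3=C12 alkene of 25 into conjugation with the new C1 carbonyl. C11 cannot epimerise, and no oxygen is left on C5 to fragment.

**Step 18**
Reactants: 26 the trione
Product: 27 (7R)-7-hydroxylongipin-2-ene-1,9-dione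
Conditions: ketoreductase (7R-selective, chosen from a screening panel), NADP+ (cat.), i-PrOH, phosphate buffer pH 7, DMSO (10%), 30 °C
Reagents that add atoms: none
Why: enzymatic mono-reduction of a 1,3-diketone; the enzyme pocket, not the substrate, selects C7 over C9 and C1 and the carbonyl face, which sets C7 as R. Neutral pH avoids retro-aldol opening of the β-hydroxy ketone.

**Step 19**
Reactants: 27 the C7 alcohol; 28 3-methylbutanal
Product: 29 (7R,9R)-9-hydroxy-7-(3-methylbutanoyloxy)longipin-2-en-1-one
Conditions: SmI2 (30 mol %, premixed with 28), 28 (6 equiv), THF, −10 °C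
Reagents that add atoms: none
Why: Evans–Tishchenko reduction; the hemiacetal of the C7 hydroxyl with 28, bound to trivalent samarium together with the C9 carbonyl, transfers its hydride to C9 through a six-membered transition state from the side of O7. The C9 hydroxyl therefore ends anti to C7 (9R) and the acyl group ends on O7 as the isovalerate. Premixing consumes the SmI2 before the enone is exposed to it.

**Step 20**
Reactants: 29 the C9 alcohol; 30 3-methylbut-2-enoyl chloride
Product: 31 (4R,5S,7R,9R,10R,11R)-7-(3-methylbutanoyloxy)-9-(3-methylbut-2-enoyloxy)longipin-2-en-1-one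
Conditions: 30, pyridine, DMAP (cat.), CH2Cl2, 0 °C to rt
Reagents that add atoms: none
Why: acylation of the remaining secondary alcohol; pyridine rather than a trialkylamine limits vinylketene formation from 30 and hence deconjugation of the senecioate.

## Compound list

1 | 1-(tert-butyldimethylsilyloxy)propan-2-one | CC(=O)CO[Si](C)(C)C(C)(C)C | starting material
2 | triethyl phosphonoacetate | CCOC(=O)CP(=O)(OCC)OCC | starting material
3 | ethyl (2E)-4-(tert-butyldimethylsilyloxy)-3-methylbut-2-enoate | CCOC(=O)/C=C(\C)CO[Si](C)(C)C(C)(C)C | intermediate
4 | (2E)-4-(tert-butyldimethylsilyloxy)-3-methylbut-2-en-1-ol | OC/C=C(\C)CO[Si](C)(C)C(C)(C)C | intermediate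
5 | (2E)-4-(tert-butyldimethylsilyloxy)-3-methylbut-2-enal | O=C/C=C(\C)CO[Si](C)(C)C(C)(C)C | intermediate
6 | ethyl 3-methylbut-2-enoate | CCOC(=O)C=C(C)C | starting material
7 | 1-ethoxy-1-(tert-butyldimethylsilyloxy)-3-methylbuta-1,3-diene | CCOC(=CC(C)=C)O[Si](C)(C)C(C)(C)C | intermediate
8 | ethyl (2E,5S,6E)-8-(tert-butyldimethylsilyloxy)-5-hydroxy-3,7-dimethylocta-2,6-dienoate | CCOC(=O)/C=C(\C)C[C@H](O)/C=C(\C)CO[Si](C)(C)C(C)(C)C | intermediate
9 | ethyl (2E,5S,6E)-8-(tert-butyldimethylsilyloxy)-5-(tert-butyldiphenylsilyloxy)-3,7-dimethylocta-2,6-dienoate | CCOC(=O)/C=C(\C)C[C@H](O[Si](c1ccccc1)(c1ccccc1)C(C)(C)C)/C=C(\C)CO[Si](C)(C)C(C)(C)C | intermediate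
10 | (2E,5S,6E)-8-(tert-butyldimethylsilyloxy)-5-(tert-butyldiphenylsilyloxy)-3,7-dimethylocta-2,6-dienoic acid | OC(=O)/C=C(\C)C[C@H](O[Si](c1ccccc1)(c1ccccc1)C(C)(C)C)/C=C(\C)CO[Si](C)(C)C(C)(C)C | intermediate
11 | acid chloride of 10 | ClC(=O)/C=C(\C)C[C@H](O[Si](c1ccccc1)(c1ccccc1)C(C)(C)C)/C=C(\C)CO[Si](C)(C)C(C)(C)C | intermediate (not isolated)
12 | (5S,6E)-8-(tert-butyldimethylsilyloxy)-5-(tert-butyldiphenylsilyloxy)-7-methyl-3-methylideneocta-1,6-dien-1-one (vinylketene) | O=C=CC(=C)C[C@H](O[Si](c1ccccc1)(c1ccccc1)C(C)(C)C)/C=C(\C)CO[Si](C)(C)C(C)(C)C | intermediate (not isolated)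
13 | 7-[(tert-butyldimethylsilyloxy)methyl]-2-(tert-butyldiphenylsilyloxy)-7-methyl-4-methylidenebicyclo[3.1.1]heptan-6-one (silyloxy syn to the carbonyl bridge; 7-methyl syn to the three-carbon bridge) | CC(C)(C)[Si](C)(C)OC[C@]1(C)[C@@H]2C(=O)[C@H]1[C@@H](O[Si](c3ccccc3)(c3ccccc3)C(C)(C)C)CC2=C | intermediate
14 | 2-(tert-butyldiphenylsilyloxy)-7-(hydroxymethyl)-7-methyl-4-methylidenebicyclo[3.1.1]heptan-6-one | OC[C@]1(C)[C@@H]2C(=O)[C@H]1[C@@H](O[Si](c3ccccc3)(c3ccccc3)C(C)(C)C)CC2=C | intermediate
15 | 2-(tert-butyldiphenylsilyloxy)-7-methyl-4-methylidene-6-oxobicyclo[3.1.1]heptane-7-carbaldehyde | O=C[C@]1(C)[C@@H]2C(=O)[C@H]1[C@@H](O[Si](c3ccccc3)(c3ccccc3)C(C)(C)C)CC2=C | intermediate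
16 | 3-methylbutan-2-one | CC(C)C(C)=O | starting material
17 | 2-(tert-butyldiphenylsilyloxy)-7-(1-hydroxy-4-methyl-3-oxopentyl)-7-methyl-4-methylidenebicyclo[3.1.1]heptan-6-one (C9 epimers) | CC(C)C(=O)CC(O)[C@]1(C)[C@@H]2C(=O)[C@H]1[C@@H](O[Si](c3ccccc3)(c3ccccc3)C(C)(C)C)CC2=C | intermediate
18 | 1-[2-(tert-butyldiphenylsilyloxy)-7-methyl-4-methylidene-6-oxobicyclo[3.1.1]heptan-7-yl]-4-methylpentane-1,3-dione | CC(C)C(=O)CC(=O)[C@]1(C)[C@@H]2C(=O)[C@H]1[C@@H](O[Si](c3ccccc3)(c3ccccc3)C(C)(C)C)CC2=C | intermediate
19 | dilithium dianion of 18 (C6/C8 dienediolate) | [Li+].[Li+].CC(C)=C([O-])C=C([O-])[C@]1(C)[C@@H]2C(=O)[C@H]1[C@@H](O[Si](c3ccccc3)(c3ccccc3)C(C)(C)C)CC2=C | intermediate (not isolated)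
20 | (1S)-1-(tert-butyldiphenylsilyloxy)-5-hydroxylongipin-3(12)-ene-7,9-dione | O=C1CC(=O)C(C)(C)[C@]2(O)[C@H]3[C@@H](O[Si](c4ccccc4)(c4ccccc4)C(C)(C)C)CC(=C)[C@@H]2[C@]31C | intermediate
21 | (1S)-1,5-dihydroxylongipin-3(12)-ene-7,9-dione | O=C1CC(=O)C(C)(C)[C@]2(O)[C@H]3[C@@H](O)CC(=C)[C@@H]2[C@]31C | intermediate
22 | 1,5-O-thiocarbonyl derivative of 21 (cyclic thionocarbonate) | O=C1CC(=O)C(C)(C)[C@]2(OC(=S)O4)[C@H]3[C@@H]4CC(=C)[C@@H]2[C@]31C | intermediate
23 | (1S)-1-[(tributylstannylsulfanyl)carbonyloxy]longipin-3(12)-ene-7,9-dione | O=C1CC(=O)C(C)(C)[C@@H]2[C@H]3[C@@H](OC(=O)S[Sn](CCCC)(CCCC)CCCC)CC(=C)[C@@H]2[C@]31C | intermediate (not isolated)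
24 | (1S)-1-hydroxylongipin-3(12)-ene-7,9-dione | O=C1CC(=O)C(C)(C)[C@@H]2[C@H]3[C@@H](O)CC(=C)[C@@H]2[C@]31C | intermediate
25 | longipin-3(12)-ene-1,7,9-trione | O=C1CC(=O)C(C)(C)[C@@H]2[C@H]3C(=O)CC(=C)[C@@H]2[C@]31C | intermediate (not isolated)
26 | (4R,5S,10R,11R)-longipin-2-ene-1,7,9-trione | O=C1CC(=O)C(C)(C)[C@@H]2[C@H]3C(=O)C=C(C)[C@@H]2[C@]31C | intermediate
27 | (7R)-7-hydroxylongipin-2-ene-1,9-dione | O=C1C[C@@H](O)C(C)(C)[C@@H]2[C@H]3C(=O)C=C(C)[C@@H]2[C@]31C | intermediate
28 | 3-methylbutanal | CC(C)CC=O | starting material
29 | (7R,9R)-9-hydroxy-7-(3-methylbutanoyloxy)longipin-2-en-1-one | O[C@@H]1C[C@@H](OC(=O)CC(C)C)C(C)(C)[C@@H]2[C@H]3C(=O)C=C(C)[C@@H]2[C@]31C | intermediate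
30 | 3-methylbut-2-enoyl chloride | CC(C)=CC(Cl)=O | starting material
31 | (4R,5S,7R,9R,10R,11R)-7-(3-methylbutanoyloxy)-9-(3-methylbut-2-enoyloxy)longipin-2-en-1-one | CC(C)=CC(=O)O[C@@H]1C[C@@H](OC(=O)CC(C)C)C(C)(C)[C@@H]2[C@H]3C(=O)C=C(C)[C@@H]2[C@]31C | target

## Step count and least certain steps

Total: 20 steps. Longest linear sequence: 19 steps (steps 1–3 and 5–20); step 4 is a one-step side branch.

**Step 13 (key step).** The second deprotonation at the hindered tertiary C6–H may be too slow, so that the amide base attacks the cyclobutanone or the monoanion reacts reversibly through C8. The closure also requires the C6 enolate to twist out of conjugation, and the adduct may revert by retro-aldol reaction if it warms before the quench. Migration of the silyl group from O1 to the new O5 alkoxide would be harmless, since step 14 removes it from either oxygen. Fallback (from 15, returning at 20): the C6 enolate is made reductively instead of by deprotonation. A boron aldol reaction of 15 with 3-bromo-3-methylbutan-2-one (n-Bu2BOTf, i-Pr2NEt) should give the bromo aldol F1, which is silylated (Et3SiOTf, 2,6-lutidine) to the triethylsilyl ether F2. SmI2 (2.2 equiv, THF, −78 °C) then cleaves the C–Br bond and forms the samarium enolate at C6 only (Reformatsky type), which closes onto C5 to the tricyclic silyl ether F3. Buffered HF·pyridine gives the C9 alcohol F4, and Dess–Martin oxidation of that secondary alcohol, which leaves the tertiary C5 hydroxyl alone, leads to 20.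

**Step 8.** The alkene carries two allylic C–O bonds and is less nucleophilic than a simple trisubstituted alkene, so oligomerisation of the vinylketene under hot amine/ammonium chloride conditions may outrun the cycloaddition. Incomplete transfer of chirality from the carbinol (tether reaching the other alkene face) would give the diastereomer with the mirror-image cage, which would have to be separated. Fallback (from 5, returning at 13): vinylketene 12 is generated without base by a Wolff rearrangement. A catalytic asymmetric Nozaki–Hiyama–Kishi 2-bromoallylation of 5 (CrCl2, chiral sulfonamide ligand, Mn, 2,3-dibromopropene) gives the bromo alcohol F5, which is silylated to the tert-butyldiphenylsilyl ether F6. Bromine–lithium exchange (t-BuLi, −78 °C) and acylation with N-methoxy-N-methylacetamide give the methyl enone F7. Detrifluoroacetylative diazo transfer (LiN(SiMe3)2, 2,2,2-trifluoroethyl trifluoroacetate, to the trifluoroacetyl ketone F8; then methanesulfonyl azide, Et3N) gives the diazo ketone F9. Irradiation of F9 in hot toluene releases 12 slowly and at low concentration, and 12 cyclises to 13.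

**Step 16.** The ring may open on the C1 side, leaving the oxygen on C5. The C5 radical, which is β to the C7 carbonyl, may also undergo a 1,2-acyl shift to C6 before it is reduced; the high stannane concentration is chosen to outrun this. Fallback (from 20, returning at 24): the tertiary alcohol is derivatised with the smallest possible thiocarbonyl reagent while C1 is still silylated. KN(SiMe3)2 (2.2 equiv), CS2 and MeI (1 equiv) should give the S-methyl xanthate F10, which cannot undergo Chugaev elimination because no β-hydrogen can give a viable alkene. n-Bu3SnH/AIBN then gives the deoxygenated silyl ether F11, and n-Bu4NF/AcOH gives 24.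

**Step 18.** No enzyme of the panel may accept the bulky cage diketone, or reduction may occur at C9 or at the enone carbonyl, or from the wrong face. Fallback (from 26, returning at 27, no new compound): Noyori–Ikariya asymmetric transfer hydrogenation with RuCl(p-cymene)(TsDPEN) and HCO2H/Et3N, which is known to stop 1,3-diketones at the hydroxy ketone and to leave C=C bonds alone; the catalyst antipode is matched to the 7R carbinol.

**Step 19.** The hemiacetal may fail to reach the C9 carbonyl within the rigid seven-membered ring, so that hydride transfer is slow and retro-aldol opening of the β-hydroxy ketone or 1,3-acyl migration in the product takes over. Fallback (from 27, returning at 29): the two events are separated. Acylation of the C7 hydroxyl under acidic conditions (3-methylbutanoic anhydride, Sc(OTf)3 cat., MeCN, −20 °C, to avoid β-elimination) gives the keto ester F12. Its C9 carbonyl is then reduced by a second ketoreductase selected for the 9R alcohol at pH 7, which gives 29.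

## Further compounds

F1 | step 13 | 7-(4-bromo-1-hydroxy-4-methyl-3-oxopentyl)-2-(tert-butyldiphenylsilyloxy)-7-methyl-4-methylidenebicyclo[3.1.1]heptan-6-one (C9 epimers) | CC(C)(Br)C(=O)CC(O)[C@]1(C)[C@@H]2C(=O)[C@H]1[C@@H](O[Si](c3ccccc3)(c3ccccc3)C(C)(C)C)CC2=C
F2 | step 13 | triethylsilyl ether of F1 | CC(C)(Br)C(=O)CC(O[Si](CC)(CC)CC)[C@]1(C)[C@@H]2C(=O)[C@H]1[C@@H](O[Si](c3ccccc3)(c3ccccc3)C(C)(C)C)CC2=C
F3 | step 13 | (1S)-1-(tert-butyldiphenylsilyloxy)-5-hydroxy-9-(triethylsilyloxy)longipin-3(12)-en-7-one (C9 epimers) | CC[Si](CC)(CC)OC1CC(=O)C(C)(C)[C@]2(O)[C@H]3[C@@H](O[Si](c4ccccc4)(c4ccccc4)C(C)(C)C)CC(=C)[C@@H]2[C@]31C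
F4 | step 13 | (1S)-1-(tert-butyldiphenylsilyloxy)-5,9-dihydroxylongipin-3(12)-en-7-one (C9 epimers) | OC1CC(=O)C(C)(C)[C@]2(O)[C@H]3[C@@H](O[Si](c4ccccc4)(c4ccccc4)C(C)(C)C)CC(=C)[C@@H]2[C@]31C
F5 | step 8 | (4S,5E)-2-bromo-7-(tert-butyldimethylsilyloxy)-6-methylhepta-1,5-dien-4-ol | C=C(Br)C[C@H](O)/C=C(\C)CO[Si](C)(C)C(C)(C)C
F6 | step 8 | tert-butyldiphenylsilyl ether of F5 | C=C(Br)C[C@H](O[Si](c1ccccc1)(c1ccccc1)C(C)(C)C)/C=C(\C)CO[Si](C)(C)C(C)(C)C
F7 | step 8 | (5S,6E)-8-(tert-butyldimethylsilyloxy)-5-(tert-butyldiphenylsilyloxy)-7-methyl-3-methylideneoct-6-en-2-one | CC(=O)C(=C)C[C@H](O[Si](c1ccccc1)(c1ccccc1)C(C)(C)C)/C=C(\C)CO[Si](C)(C)C(C)(C)C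
F8 | step 8 | 1-trifluoroacetyl derivative of F7 | O=C(CC(=O)C(=C)C[C@H](O[Si](c1ccccc1)(c1ccccc1)C(C)(C)C)/C=C(\C)CO[Si](C)(C)C(C)(C)C)C(F)(F)F
F9 | step 8 | (5S,6E)-8-(tert-butyldimethylsilyloxy)-5-(tert-butyldiphenylsilyloxy)-1-diazo-7-methyl-3-methylideneoct-6-en-2-one | [N-]=[N+]=CC(=O)C(=C)C[C@H](O[Si](c1ccccc1)(c1ccccc1)C(C)(C)C)/C=C(\C)CO[Si](C)(C)C(C)(C)C
F10 | step 16 | O-[(1S)-1-(tert-butyldiphenylsilyloxy)-7,9-dioxolongipin-3(12)-en-5-yl] S-methyl dithiocarbonate | O=C1CC(=O)C(C)(C)[C@]2(OC(=S)SC)[C@H]3[C@@H](O[Si](c4ccccc4)(c4ccccc4)C(C)(C)C)CC(=C)[C@@H]2[C@]31C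
F11 | step 16 | (1S)-1-(tert-butyldiphenylsilyloxy)longipin-3(12)-ene-7,9-dione | O=C1CC(=O)C(C)(C)[C@@H]2[C@H]3[C@@H](O[Si](c4ccccc4)(c4ccccc4)C(C)(C)C)CC(=C)[C@@H]2[C@]31C
F0 | step 18 | none | none
F12 | step 19 | (7R)-7-(3-methylbutanoyloxy)longipin-2-ene-1,9-dione | O=C1C[C@@H](OC(=O)CC(C)C)C(C)(C)[C@@H]2[C@H]3C(=O)C=C(C)[C@@H]2[C@]31C
A1 | alternative 1 | tricyclic bridgehead-silyloxy norbornene with endo boronate | COc1ccc(cc1)CO[C@@H]1C[C@@H](O[Si](C)(C)C(C)(C)C)C(C)(C)[C@@H]2[C@@H](B4OC(C)(C)C(C)(C)O4)[C@@]3(O[Si](CC)(CC)CC)C=C(C)[C@@H]2[C@]31C
A2 | alternative 1 | 5,5-disubstituted 1-(triethylsilyloxy)cyclopentadiene with tethered E-vinylboronate | COc1ccc(cc1)CO[C@H](C[C@@H](O[Si](C)(C)C(C)(C)C)C(C)(C)/C=C/B1OC(C)(C)C(C)(C)O1)[C@]1(C)C=C(C)C=C1O[Si](CC)(CC)CC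
A3 | alternative 2 | α-longipinene | C1CCC(C)(C)[C@@H]2[C@H]3CC=C(C)[C@@H]2[C@]31C
A4 | alternative 2 | (2E,6E)-farnesyl diphosphate | CC(C)=CCC/C(C)=C/CC/C(C)=C/COP(O)(=O)OP(O)(O)=O
A5 | alternative 3 | tricyclic 2-en-1-one bis(ethylene ketal) lacking the C3 methyl | C15(OCCO5)CC4(OCCO4)C(C)(C)[C@@H]2[C@H]3C(=O)C=C[C@@H]2[C@]31C
A6 | alternative 3 | meso bicyclo[1.1.0]butane bridged by the C6–C9 chain (bis(ethylene ketal)) | CC12C3C1C3C(C)(C)C1(OCCO1)CC21OCCO1
A7 | alternative 3 | cyclopropenone | O=C1C=C1
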